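The readings come from a simulation with constants of no real substance, and the scatter is random.

Compare the two earlier runs at a single time on the rise of product.

| flask | substrate | remark | time |
|---|---|---|---|
| north-east | 0.070 M | run made earlier |  |
| west | 0.11 M | run made earlier |  |
| flask | 0.050 M |  | 5.0 d |

| run | time / d | product / % |
|---|---|---|
| north-east | 0.208 | 6.0 |
| north-east | 0.500 | 10.1 |
| north-east | 1.04 | 11.2 |
| north-east | 2.50 | 9.4 |
| north-east | 5.00 | 8.0 |
| west | 0.208 | 5.5 |
| west | 0.500 | 9.9 |
| west | 1.04 | 10.9 |
| west | 2.50 | 9.1 |
| west | 5.00 | 8.1 |

(scatter of a reading: 0.3 percentage points)

- what was read earlier has a scatter of 0.3 percentage points, one standard deviation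

- the best time, 5.0 d at the latest, for product
- the amount of product, in percent of the substrate charged, at that time
- the first time at which product reaches 7.7 %, in the same percent

I take 0.500 d, where the north-east run reads 10.1 % from 0.070 M of substrate. Two extremes are easy to reckon. If the rate ignored the substrate concentration (zero order), the same molar amount would form, so the west run, charged with 0.11 M, should read 6.43 %. If the rate went with the square of that concentration (second order), the percent would grow with the charge, so the west run should read 15.9 %. The west run reads 9.9 %, between the two.

Let n be the apparent order, one plus the logarithm of the ratio of the two percentages, west to north-east, over the logarithm of the ratio of the two charges, west to north-east; here 0.956. The percent at a fixed time on the rise then goes as the charge to the power n minus one. The two readings differ by 0.2 percentage points against a scatter of 0.3 points, so I can't tell n from one.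

Scaling the north-east reading to the flask's 0.050 M, I get 10.3 % at 0.500 d, an estimate that carries the scatter of the readings. This reckoning is mine, and it gives no peak. The forecast reads 0.9 d (0.7 d to 1.2 d) for the best time, 11.1 % (10.7 % to 11.6 %) for the best, and 0.31 d (0.27 d to 0.35 d) for the first time, since “the steps look first order overall”.

The flask gives its best, 11.0 %, at 0.895 d, and first reaches 7.7 % at 0.317 d, each inside the forecast's range.

    product ⇌ intermediate A (K = 1.90, k = 0.0606 h⁻¹)
    intermediate C → product (k = 0.0154 h⁻¹)
    substrate → intermediate A (k = 0.329 h⁻¹)
    intermediate A ⇌ intermediate B (K = 4.70, k = 0.202 h⁻¹)
    substrate ⇌ intermediate C (K = 1.59, k = 0.313 h⁻¹)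

At that best time the flask holds 63.0 % of intermediate B, which a curve of product doesn't show. Put to use once more, n scaled the north-east reading to 10.3 % at 0.500 d, and the flask holds 9.86 % then, lower by 0.44 points.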